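**Retrosynthetic overview**

- Numbering of the target (1H,3H-furo[3,4-c]furan): C1H(guaiacyl)–O2–C3H2–C3a(OH)–C4H(syringyl)–O5–C6H2–C6a(H). Ring A = C3a/C4/O5/C6/C6a (syringyl ring); ring B = C1/O2/C3/C3a/C6a (guaiacyl ring).
- Enabling feature: in ring A the three-atom unit C6–O5–C4 is attached to the rest only through the two adjacent ring-fusion carbons C6a and C3a, and C3a carries oxygen. Ring A is therefore the [3+2] adduct of a carbonyl ylide CH2–O–CH(syringyl) with the enol C3a=C6a double bond of an α-keto lactone.
- Key disconnection: C6–C6a and C4–C3a in one operation, giving the carbonyl ylide from O-benzylsyringaldehyde and (S)-3-benzyloxy-5-(O-benzylguaiacyl)furan-2(5H)-one. The latter is ring B at the lactone level (C3 as C=O), with the tertiary OH masked as an enol benzyl ether.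
- Ring order: ring B first (butenolide from O-benzylvanillin by catalytic asymmetric 2-(ethoxycarbonyl)allylation, excision of the methylene carbon, O-benzylation). Ring A follows by the cycloaddition, which sets C4, C3a and C6a from C1. C3 is then lowered to CH2 (lactone → diol → cycloetherification) and the three benzyl groups are removed.

Key step: step 7

Assumption: the two O-benzyl aldehydes, ethyl 2-(bromomethyl)acrylate and (trimethylsilyl)methanol are purchased; locants in the Why lines are those of the target unless a compound number is attached.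

**Route**

Step 1
Reactants: 1 4-(benzyloxy)-3-methoxybenzaldehyde; 2 ethyl 2-(bromomethyl)acrylate
Product: 5 (S)-5-[4-(benzyloxy)-3-methoxyphenyl]-3-methylidenedihydrofuran-2(3H)-one, via silyl ether 3 (not isolated), via hydroxy ester 4 (not isolated)
Conditions: CrCl2 (10 mol %), chiral tridentate carbazole-bis(oxazoline) ligand (12 mol %, enantiomer that directs Si-face addition), Mn powder, Me3SiCl, i-Pr2NEt (cat.), THF, 0 °C to rt; aq. citric acid; then pyridinium p-toluenesulfonate (cat.), PhMe, 50 °C
Reagents that add atoms: none
Why: Catalytic enantioselective Nozaki–Hiyama–Kishi 2-(alkoxycarbonyl)allylation, in which the allylchromium species from 2 adds to 1 through a closed six-membered transition state on the Si face selected by the chiral chromium complex (this sets the S benzylic centre, the later C1), after which the γ-hydroxy ester lactonises under weakly acidic conditions that should not ionise the benzylic C–O bond.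

Step 2
Reactants: 5
Product: 6 (5S)-5-[4-(benzyloxy)-3-methoxyphenyl]-3-hydroxy-3-(hydroxymethyl)dihydrofuran-2(3H)-one (either configuration at C3)
Conditions: OsO4 (2 mol %), N-methylmorpholine N-oxide, acetone/H2O, rt; Na2SO3 quench, filtration through silica
Reagents that add atoms: N-methylmorpholine N-oxide, C[N+]1([O-])CCOCC1 (terminal oxidant, oxygen passed on through OsO4, O=[Os](=O)(=O)=O); water, O
Why: Upjohn dihydroxylation, in which OsO4 attacks only the exocyclic 1,1-disubstituted alkene (arenes and benzyl ether are inert), the new tertiary centre needs no control because it is destroyed in step 3, and the osmium is removed before the oxidation-sensitive enol is made.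

Step 3
Reactants: 6
Product: 7 (S)-5-[4-(benzyloxy)-3-methoxyphenyl]-3-hydroxyfuran-2(5H)-one (enol form of the 2,3-dioxo lactone)
Conditions: NaIO4 (1.2 equiv), THF/H2O, 0 °C to rt
Reagents that add atoms: none
Why: Periodate glycol cleavage (Malaprade reaction) removes the hydroxymethyl carbon as formaldehyde and gives the α-keto lactone, which rests as the conjugated enol, while C5 is untouched and the acidic enol OH shields the γ-position from deprotonation.

Step 4
Reactants: 7
Product: 8 (S)-3-(benzyloxy)-5-[4-(benzyloxy)-3-methoxyphenyl]furan-2(5H)-one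
Conditions: BnOH, PPh3, diisopropyl azodicarboxylate, THF, 0 °C
Reagents that add atoms: benzyl alcohol, OCc1ccccc1
Why: Mitsunobu O-alkylation, for which the acidic enol of the α-keto lactone is a competent pronucleophile, so that the enol ether forms under essentially neutral conditions and the base-mediated γ-deprotonation (racemisation through the 2-oxidofuran) that a carbonate alkylation would risk is avoided.

Step 5
Reactants: 9 4-(benzyloxy)-3,5-dimethoxybenzaldehyde; 10 (trimethylsilyl)methanol
Product: 11 bis[(trimethylsilyl)methyl] acetal of 9, that is 2-(benzyloxy)-5-{bis[(trimethylsilyl)methoxy]methyl}-1,3-dimethoxybenzene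
Conditions: 10 (2.5 equiv), pyridinium p-toluenesulfonate (cat.), benzene, reflux, Dean–Stark trap
Reagents that add atoms: none
Why: Acid-catalysed acetalisation driven by azeotropic removal of water, with the α-silyl alcohol stable to the weakly acidic catalyst.

Step 6
Reactants: 11
Product: 12 {[chloro(4-(benzyloxy)-3,5-dimethoxyphenyl)methoxy]methyl}trimethylsilane (racemic α-chloro ether, used crude)
Conditions: AcCl (1.05 equiv), CH2Cl2, 0 °C to rt; volatiles removed in vacuo; used at once as a MeCN solution
Reagents that add atoms: acetyl chloride, CC(=O)Cl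
Why: Cleavage of a dialkyl acetal by an acyl chloride (aryl-stabilised oxocarbenium ion, then chloride capture) is the standard entry to α-chlorobenzyl ethers and leaves the C–Si bond and the aryl benzyl ether intact, and the new centre is racemic but is planarised in step 7.

Step 7
Reactants: 8; 12
Product: 14 (3S,3aR,6R,6aR)-6a-(benzyloxy)-3-[4-(benzyloxy)-3-methoxyphenyl]-6-[4-(benzyloxy)-3,5-dimethoxyphenyl]tetrahydro-1H,3H-furo[3,4-c]furan-1-one, via carbonyl ylide 13 (not isolated)
Conditions: 12 (2.5 equiv, slow addition), CsF (flame-dried, 5 equiv), MeCN, 0 °C to rt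
Reagents that add atoms: none
Why: Fluoride attacks silicon of 12 while chloride departs (1,3-elimination through the aryl-stabilised oxocarbenium ion) and releases the non-stabilised carbonyl ylide 13, which adds across the electron-poor C3=C4 bond of 8 in a concerted but asynchronous 1,3-dipolar cycloaddition. The closest known reaction type is the CsF-induced generation of carbonyl ylides from α-chloroalkyl (trimethylsilyl)methyl ethers and their [3+2] addition to acrylates, fumarates and enones. Ring A of the target (C3a–C4–O5–C6–C6a) is closed by this intermolecular suprafacial [3+2] addition, both C–C bonds forming on one face of the butenolide, so the ring fusion can only be cis. Regiochemistry is set by both frontier interactions and by the polar limit: the unsubstituted CH2 terminus (more nucleophilic, larger HOMO coefficient) bonds to the lactone β-carbon C4 of 8 (future C6a), and the oxocarbenium-like ArCH terminus bonds to the benzyloxy-bearing, enol-ether-like α-carbon C3 of 8 (future C3a), the intermediate charge pattern being an aryl-stabilised oxocarbenium ion beside a lactone enolate. The ring-fusion centres C3a and C6a are controlled by the C5 aryl group of 8, which shields one face so that the dipole adds anti to it, and C4 is controlled by the E (aryl anti) geometry of the ylide together with the exo transition state, in which the dipole oxygen and the developing ring point away from the lactone ring, so that the syringyl group ends on the convex face, cis to the benzyloxy group. The step needs capture of the short-lived ylide (slow addition of excess 12 to 8), regio-, face- and exo-selectivity (as described) and preservation of the base-sensitive γ-centre of 8 (weakly basic suspended CsF at low temperature, no other acidic site).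

Step 8
Reactants: 14
Product: 15 [(2R,3S,4R)-3-(benzyloxy)-2-[4-(benzyloxy)-3,5-dimethoxyphenyl]-4-{(S)-[4-(benzyloxy)-3-methoxyphenyl](hydroxy)methyl}oxolan-3-yl]methanol
Conditions: LiAlH4, THF, 0 °C; Fieser work-up
Reagents that add atoms: none
Why: Hydride reduction of the lactone to the 1,4-diol, in which no stereocentre can be affected because the lactone α-carbon is quaternary and the benzyl ethers and ring A are inert to LiAlH4.

Step 9
Reactants: 15
Product: 17 (1S,3aS,4R,6aR)-3a-(benzyloxy)-1-[4-(benzyloxy)-3-methoxyphenyl]-4-[4-(benzyloxy)-3,5-dimethoxyphenyl]tetrahydro-1H,3H-furo[3,4-c]furan, via primary tosylate 16 (not isolated)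
Conditions: NaH (2.5 equiv), N-tosylimidazole (1.05 equiv), THF, 0 °C to rt
Reagents that add atoms: none
Why: One-pot sulfonylation and Williamson etherification, in which the less hindered primary alkoxide is tosylated and the benzylic alkoxide displaces the tosylate in a 5-exo-tet closure (helped by the Thorpe–Ingold effect of the quaternary carbon) at a non-stereogenic carbon, so ring B forms with retention at C1 and the benzyl-protected tertiary oxygen cannot compete by epoxide formation.

Step 10
Reactants: 17
Product: 18 fraxiresinol, (1S,3aS,4R,6aR)-4-(4-hydroxy-3,5-dimethoxyphenyl)-1-(4-hydroxy-3-methoxyphenyl)tetrahydro-1H,3H-furo[3,4-c]furan-3a(4H)-ol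
Conditions: H2 (1 atm), Pd(OH)2/C, EtOAc/EtOH, rt; stopped when the tertiary benzyl ether is consumed
Reagents that add atoms: none
Why: Heterogeneous hydrogenolysis cleaves the three PhCH2–O bonds (the two aryl benzyl ethers quickly, the tertiary alkyl benzyl ether more slowly), whereas the ring benzylic C–O bonds are secondary, flanked by the ring-fusion carbons and attached to electron-rich arenes and should react much more slowly, so no stereocentre is touched.

**Compound list**

1 | 4-(benzyloxy)-3-methoxybenzaldehyde | COc1cc(C=O)ccc1OCc1ccccc1 | starting material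
2 | ethyl 2-(bromomethyl)acrylate | C=C(CBr)C(=O)OCC | starting material
3 | ethyl (S)-4-[4-(benzyloxy)-3-methoxyphenyl]-2-methylidene-4-[(trimethylsilyl)oxy]butanoate (silyl ether, not isolated) | CCOC(=O)C(=C)C[C@H](O[Si](C)(C)C)c1ccc(OCc2ccccc2)c(OC)c1 | intermediate
4 | ethyl (S)-4-[4-(benzyloxy)-3-methoxyphenyl]-4-hydroxy-2-methylidenebutanoate (hydroxy ester, not isolated) | CCOC(=O)C(=C)C[C@H](O)c1ccc(OCc2ccccc2)c(OC)c1 | intermediate
5 | (S)-5-[4-(benzyloxy)-3-methoxyphenyl]-3-methylidenedihydrofuran-2(3H)-one | C=C1C[C@@H](c2ccc(OCc3ccccc3)c(OC)c2)OC1=O | intermediate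
6 | (5S)-5-[4-(benzyloxy)-3-methoxyphenyl]-3-hydroxy-3-(hydroxymethyl)dihydrofuran-2(3H)-one (C3 epimers) | OCC1(O)C[C@@H](c2ccc(OCc3ccccc3)c(OC)c2)OC1=O | intermediate
7 | (S)-5-[4-(benzyloxy)-3-methoxyphenyl]-3-hydroxyfuran-2(5H)-one | OC1=C[C@@H](c2ccc(OCc3ccccc3)c(OC)c2)OC1=O | intermediate
8 | (S)-3-(benzyloxy)-5-[4-(benzyloxy)-3-methoxyphenyl]furan-2(5H)-one | c1ccccc1COC1=C[C@@H](c2ccc(OCc3ccccc3)c(OC)c2)OC1=O | intermediate
9 | 4-(benzyloxy)-3,5-dimethoxybenzaldehyde | COc1cc(C=O)cc(OC)c1OCc1ccccc1 | starting material
10 | (trimethylsilyl)methanol | C[Si](C)(C)CO | starting material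
11 | 2-(benzyloxy)-5-{bis[(trimethylsilyl)methoxy]methyl}-1,3-dimethoxybenzene | COc1cc(C(OC[Si](C)(C)C)OC[Si](C)(C)C)cc(OC)c1OCc1ccccc1 | intermediate
12 | {[chloro(4-(benzyloxy)-3,5-dimethoxyphenyl)methoxy]methyl}trimethylsilane (racemic) | COc1cc(C(Cl)OC[Si](C)(C)C)cc(OC)c1OCc1ccccc1 | intermediate
13 | (E)-carbonyl ylide ArCH=O(+)–CH2(−) with Ar = 4-(benzyloxy)-3,5-dimethoxyphenyl (not isolated) | [CH2-]/[O+]=C/c1cc(OC)c(OCc2ccccc2)c(OC)c1 | intermediate
14 | (3S,3aR,6R,6aR)-6a-(benzyloxy)-3-[4-(benzyloxy)-3-methoxyphenyl]-6-[4-(benzyloxy)-3,5-dimethoxyphenyl]tetrahydro-1H,3H-furo[3,4-c]furan-1-one | COc1cc([C@H]2OC(=O)[C@]3(OCc4ccccc4)[C@@H](c4cc(OC)c(OCc5ccccc5)c(OC)c4)OC[C@H]23)ccc1OCc1ccccc1 | intermediate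
15 | [(2R,3S,4R)-3-(benzyloxy)-2-[4-(benzyloxy)-3,5-dimethoxyphenyl]-4-{(S)-[4-(benzyloxy)-3-methoxyphenyl](hydroxy)methyl}oxolan-3-yl]methanol | COc1cc([C@@H](O)[C@H]2CO[C@H](c3cc(OC)c(OCc4ccccc4)c(OC)c3)[C@]2(CO)OCc2ccccc2)ccc1OCc1ccccc1 | intermediate
16 | primary p-toluenesulfonate of 15 (not isolated) | COc1cc([C@@H](O)[C@H]2CO[C@H](c3cc(OC)c(OCc4ccccc4)c(OC)c3)[C@]2(COS(=O)(=O)c2ccc(C)cc2)OCc2ccccc2)ccc1OCc1ccccc1 | intermediate
17 | (1S,3aS,4R,6aR)-3a-(benzyloxy)-1-[4-(benzyloxy)-3-methoxyphenyl]-4-[4-(benzyloxy)-3,5-dimethoxyphenyl]tetrahydro-1H,3H-furo[3,4-c]furan | COc1cc([C@H]2OC[C@]3(OCc4ccccc4)[C@@H](c4cc(OC)c(OCc5ccccc5)c(OC)c4)OC[C@H]23)ccc1OCc1ccccc1 | intermediate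
18 | fraxiresinol | COc1cc([C@H]2OC[C@]3(O)[C@@H](c4cc(OC)c(O)c(OC)c4)OC[C@H]23)ccc1O | target

**Step count and risks**

Total step count: 10. Longest linear sequence: 8 steps (1 → 5 → 6 → 7 → 8 → 14 → 15 → 17 → 18; steps 1, 2, 3, 4, 7, 8, 9, 10).

The three steps most likely to fail:

Step 7. The non-stabilised ylide may close to the aryl oxirane or oligomerise faster than the trisubstituted captodative alkene intercepts it. The exo preference at C4 may be weak. Fluoride may deprotonate the γ-position of 8 and erode its enantiopurity. The fallback sets out from 8 (with aldehyde 9) and comes back at 14; it uses a longer-lived, ester-stabilised ylide made under neutral conditions and then removes the ester. Slow addition of ethyl diazoacetate to 8, excess 9 and Rh2(OAc)4 (cat.) in CH2Cl2 generates the ylide by carbene transfer to the aldehyde. Its ester-bearing carbon adds to the lactone β-carbon, which should give the ethyl ester cycloadduct F1. Me3SnOH in 1,2-dichloroethane at 70 °C should hydrolyse the ethyl ester to the carboxylic acid F2. Photoredox hydrodecarboxylation (9-mesityl-10-methylacridinium tetrafluoroborate and bis(4-chlorophenyl) disulfide as catalysts, 2,6-lutidine, blue light) then replaces CO2H by H at the α-oxygenated carbon and should give 14.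

Step 9. Tosylation may occur at the secondary benzylic alkoxide, followed by ionisation with loss of configuration at C1 or elimination; alternatively the displacement at the neopentyl-type primary carbon may be too slow. The fallback sets out from 14 and comes back at 17, so it bypasses diol 15. Partial reduction with i-Bu2AlH (CH2Cl2, −78 °C) should give the lactol F3. Ionic hydrogenation with Et3SiH and BF3·OEt2 at −78 °C should then reduce the ring-B oxocarbenium ion to the cyclic ether 17, the low temperature being chosen to keep the benzylic ring C–O bonds from ionising.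

Step 10. Hydrogenolytic opening of the benzylic C–O bonds of the furofuran may compete with the slow cleavage of the hindered tertiary benzyl ether. The fallback sets out from 17 and comes back at 18 and makes no new compound (F0). It is a single-electron reductive debenzylation with lithium 4,4'-di-tert-butylbiphenylide in THF at −78 °C. The unsubstituted phenyl rings of the three benzyl groups accept an electron more readily than the alkoxy-substituted arenes, and once the aryl benzyl ethers are cleaved the resulting phenoxide rings should resist reduction, which protects the ring benzylic C–O bonds.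

**Further compounds**

F1 | step 7 | ethyl 6a-(benzyloxy)-3-[4-(benzyloxy)-3-methoxyphenyl]-6-[4-(benzyloxy)-3,5-dimethoxyphenyl]-1-oxohexahydrofuro[3,4-c]furan-4-carboxylate (configuration of 14, either epimer at C4) | COc1cc([C@H]2OC(=O)[C@]3(OCc4ccccc4)[C@@H](c4cc(OC)c(OCc5ccccc5)c(OC)c4)OC(C(=O)OCC)[C@H]23)ccc1OCc1ccccc1
F2 | step 7 | 6a-(benzyloxy)-3-[4-(benzyloxy)-3-methoxyphenyl]-6-[4-(benzyloxy)-3,5-dimethoxyphenyl]-1-oxohexahydrofuro[3,4-c]furan-4-carboxylic acid (configuration of 14, either epimer at C4) | COc1cc([C@H]2OC(=O)[C@]3(OCc4ccccc4)[C@@H](c4cc(OC)c(OCc5ccccc5)c(OC)c4)OC(C(=O)O)[C@H]23)ccc1OCc1ccccc1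
F3 | step 9 | 6a-(benzyloxy)-3-[4-(benzyloxy)-3-methoxyphenyl]-6-[4-(benzyloxy)-3,5-dimethoxyphenyl]tetrahydro-1H,3H-furo[3,4-c]furan-1-ol (lactol of 14, both anomers) | COc1cc([C@H]2OC(O)[C@]3(OCc4ccccc4)[C@@H](c4cc(OC)c(OCc5ccccc5)c(OC)c4)OC[C@H]23)ccc1OCc1ccccc1
F0 | step 10 | none | none
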